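**Retrosynthetic overview**

1. Numbering used (eunicellane): ten-membered ring C1–C10 with C2=C3(CH3), C6–OAc, C7=CH2 (C19) and C9–OAc; cyclohexane C1, C10, C11(CH3)(OH), C12, C13, C14(iPr).
2. Target ⇒ C6 ketone; the end game is catalyst-controlled reduction, desilylation and acetylation.
3. Key disconnection: the γ,δ-unsaturated ketone array O=C6–C5–C4–C3(CH3)=C2 inside the ten-membered ring is a Claisen retron. Retro-[3,3] (break C4–C5, join the C6 oxygen to C2) gives an eight-membered 2-methylene-oxocane (ring O, C2, C1, C10, C9, C8, C7, C6) with an isopropenyl group on C2, so the carbocycle arises from the oxocane by two-atom ring expansion. The oxocane comes from the α-methylene lactone (Petasis), the lactone from a seco acid (Shiina).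
4. Seco acid ⇒ Barbier allylation of a C9 aldehyde (C8–C9) and reduction of a C2 isopropenyl ketone; both carbonyls ⇒ glycol cleavage of a cyclobutane-1,2-diol ⇒ ketene [2+2] adduct of (R)-α-phellandrene. C14 is bought; C1/C10 come from the cycloaddition, C11 from HAT hydration, C9 from Felkin control, C6 from CBS reduction.
5. Ring order: cyclohexane (purchased) → temporary cyclobutane (made, then cleaved) → eight-membered lactone → ten-membered carbocycle.

Key step: step 12

Remark: the acetoxy carbon of the cyclobutanone and both carbinol carbons of the cyclobutanediol are drawn as the expected isomers, but they become carbonyl carbons in step 5. The C2 carbinol is drawn (R), as expected from Felkin control, and becomes sp2 in the key step. Neither assignment reaches the target.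

**Route**

Step 1
Reactants: 1 (R)-(−)-α-phellandrene (used in excess); 2 acetoxyacetyl chloride
Product: 4 2-methyl-7-oxo-5-(propan-2-yl)bicyclo[4.2.0]oct-2-en-8-yl acetate (cis-fused cyclobutanone; cyclobutane anti to iPr; C=O on the carbon next to the iPr-bearing side; endo-OAc), via acetoxyketene 3 (not isolated)
Conditions: Et3N, toluene, 80 °C, slow addition of 2
Reagents that add atoms: none
Why: Ketene–diene [2+2] cycloaddition: the ketene made in situ should add to the less substituted C1=C10 bond of the diene on the face opposite the isopropyl group, with the carbonyl carbon bonding to the diene terminus (C1), so the cis C1/C10 relationship comes from suprafacial addition to the alkene and its sense from the C14 centre.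

Step 2
Reactants: 4 cyclobutanone
Product: 5 2-hydroxy-2-methyl-7-oxo-5-(propan-2-yl)bicyclo[4.2.0]octan-8-yl acetate (tertiary OH anti to the cyclobutane)
Conditions: Co(acac)2 (cat.), PhSiH3, O2 (1 atm), THF, rt
Reagents that add atoms: dioxygen, O=O
Why: Mukaiyama (HAT) hydration: Markovnikov hydrogen-atom transfer gives the tertiary C11 radical, which should be trapped by O2 on the convex face anti to the cis-fused cyclobutane (OH trans to C9), while ketone and acetate are inert.

Step 3
Reactants: 5 tertiary alcohol
Product: 6 2-methyl-7-oxo-5-(propan-2-yl)-2-(triethylsilyloxy)bicyclo[4.2.0]octan-8-yl acetate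
Conditions: TESOTf, 2,6-lutidine, CH2Cl2, −78 → 0 °C
Reagents that add atoms: triethylsilyl trifluoromethanesulfonate, CC[Si](CC)(CC)OS(=O)(=O)C(F)(F)F
Why: Silyl triflate silylation of the hindered tertiary alcohol, which later blocks retro-aldol and elimination of the β-oxygenated aldehyde and competing acylation at C11–OH.

Step 4
Reactants: 6 silyl ether; 7 isopropenylmagnesium bromide (3.5 equiv)
Product: 9 2-methyl-5-(propan-2-yl)-7-(prop-1-en-2-yl)-2-(triethylsilyloxy)bicyclo[4.2.0]octane-7,8-diol (cis-diol), via bromomagnesium alkoxide adduct 8 (not isolated)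
Conditions: THF, −78 → 0 °C; aq. NH4Cl
Reagents that add atoms: none
Why: Grignard 1,2-addition to the strained cyclobutanone from the exo face, followed by cleavage of the acetate by excess reagent, should give the 1,2-diol; both carbinol configurations are irrelevant because both carbons become carbonyls in step 5.

Step 5
Reactants: 9 cyclobutane-1,2-diol
Product: 10 2-methyl-6-(2-methylprop-2-enoyl)-5-(propan-2-yl)-2-(triethylsilyloxy)cyclohexane-1-carbaldehyde (CHO and acyl cis; C9 aldehyde, C2 isopropenyl ketone)
Conditions: NaIO4, THF/pH 7 buffer, 0 °C → rt; used crude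
Reagents that add atoms: none
Why: Malaprade glycol cleavage, helped by release of cyclobutane strain, unveils the C9 aldehyde and the C2 enone at neutral pH, so the epimerisable C1 and C10 centres should stay intact.

Step 6
Reactants: 10 keto-aldehyde; 11 methyl 2-(bromomethyl)acrylate
Product: 13 methyl (4R)-4-hydroxy-2-methylidene-4-[2-methyl-6-(2-methylprop-2-enoyl)-5-(propan-2-yl)-2-(triethylsilyloxy)cyclohexyl]butanoate, via allylindium reagent 12 (not isolated)
Conditions: In powder, THF/H2O, rt
Reagents that add atoms: none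
Why: Indium-mediated Barbier allylation, chemoselective for the aldehyde over the enone; Felkin–Anh attack on the axial formyl group anti to the fully substituted C11 should give the (9R) carbinol.

Step 7
Reactants: 13 homoallylic alcohol
Product: 14 methyl (4R)-2-methylidene-4-[2-methyl-6-(2-methylprop-2-enoyl)-5-(propan-2-yl)-2-(triethylsilyloxy)cyclohexyl]-4-(triethylsilyloxy)butanoate
Conditions: TESOTf, 2,6-lutidine, CH2Cl2, −78 °C
Reagents that add atoms: triethylsilyl trifluoromethanesulfonate, CC[Si](CC)(CC)OS(=O)(=O)C(F)(F)F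
Why: Silyl triflate protection of the secondary carbinol (through the open-chain form if a hemiketal with the C2 ketone is present), which prevents γ-lactonisation onto the ester now and translactonisation later.

Step 8
Reactants: 14 enone ester
Product: 15 methyl (4R)-4-{6-[(1R)-1-hydroxy-2-methylprop-2-enyl]-2-methyl-5-(propan-2-yl)-2-(triethylsilyloxy)cyclohexyl}-2-methylidene-4-(triethylsilyloxy)butanoate
Conditions: NaBH4, CeCl3·7H2O, MeOH, −78 °C
Reagents that add atoms: none
Why: Luche 1,2-reduction of the enone leaves the acrylate untouched; Felkin–Anh addition anti to C10 should favour the (2R) alcohol, and since C2 is erased in step 12 its configuration does not reach the target.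

Step 9
Reactants: 15 hydroxy ester
Product: 16 (4R)-4-{6-[(1R)-1-hydroxy-2-methylprop-2-enyl]-2-methyl-5-(propan-2-yl)-2-(triethylsilyloxy)cyclohexyl}-2-methylidene-4-(triethylsilyloxy)butanoic acid (seco acid)
Conditions: LiOH, THF/H2O, 0 °C → rt; then aq. HCl to pH 4–5
Reagents that add atoms: lithium hydroxide, [Li+].[OH-]
Why: Saponification of the unhindered methyl ester; the triethylsilyl ethers and the allylic alcohol should be stable to LiOH at room temperature.

Step 10
Reactants: 16 seco acid
Product: 18 eight-membered α-methylene lactone (ring O, C2, C1, C10, C9, C8, C7, C6; C6=O, C7=CH2, (2R)-isopropenyl, (9R)-OTES, 11-OTES; cis-fused to the cyclohexane), via mixed anhydride 17 (not isolated)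
Conditions: MNBA, DMAP, Et3N, CH2Cl2 (0.001 M, slow addition), rt
Reagents that add atoms: none
Why: Shiina macrolactonisation at high dilution; the cis-1,2 chains on the cyclohexane and the two sp2 centres C6 and C7 preorganise the eight-membered ring, and no stereocentre is touched.

Step 11
Reactants: 18 lactone
Product: 19 2,3-dimethylene-oxocane (cyclic enol ether C6(=C5H2)–O–C2; otherwise as 18)
Conditions: Cp2TiMe2, toluene/THF, 65 °C, dark; filtration through basic alumina, used at once
Reagents that add atoms: dimethyltitanocene, C[Ti](C)(C1C=CC=C1)C1C=CC=C1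
Why: Petasis methylenation of the lactone carbonyl (titanocene methylidene [2+2] and cycloreversion) should give the enol ether at a temperature below the onset of the rearrangement, and removing titanium before heating prevents methylenation of the ketone formed in step 12.

Step 12
Reactants: 19 2,3-dimethylene-oxocane
Product: 20 (2Z,9R)-9,11-bis(triethylsilyloxy)eunicella-2,7(19)-dien-6-one (ten-membered α-methylene ketone cis-fused to the cyclohexane)
Conditions: toluene (0.005 M), BHT (cat.), base-washed sealed tube, 130 °C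
Reagents that add atoms: none
Why: Claisen ([3,3]-sigmatropic) rearrangement of the allyl vinyl ether C5H2=C6–O–C2–C3(CH3)=C4H2 embedded in the oxocane: C4–C5 forms as O–C2 breaks, the ring oxygen is expelled into the C6 carbonyl and the eight-membered heterocycle becomes the ten-membered carbocycle (two-atom ring expansion), the closest known reaction type being the Claisen ring expansion of 2-methylene-6-vinyltetrahydropyrans and their seven-membered homologues to cyclooctenones and cyclononenones. The ten-membered ring is closed by sigmatropic C–C bond formation between the exocyclic sp2 termini C5 and C4 through a chair-like six-centre transition state bridged by the chain C7–C8–C9–C10–C1, not by an end-to-end cyclisation. No stereocentre is created and the C2 centre is erased; C1, C9, C10, C11 and C14 are not involved, and neutral thermal conditions leave the α-centres untouched. The one new stereo-element, the C2=C3 geometry, should be Z because the ring torsion C6–O–C2–C1 must stay gauche in an eight-membered ring, which puts C1 pseudo-axial on the transition-state chair, whereas the E olefin would need an anti arrangement the oxocane cannot reach. The selectivity needed is rearrangement over hydrolysis or oligomerisation of the cross-conjugated alkoxydiene and over hetero-Diels–Alder dimerisation of the α-methylene ketone formed, which high dilution, base-washed glass and a radical inhibitor should secure.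

Step 13
Reactants: 20 α-methylene ketone
Product: 21 (2Z,6R,9R)-9,11-bis(triethylsilyloxy)eunicella-2,7(19)-dien-6-ol
Conditions: (S)-Me-CBS, catecholborane, toluene, −78 °C
Reagents that add atoms: none
Why: Corey–Bakshi–Shibata reduction: with the alkenyl branch C7 as the large substituent the (S)-catalyst should deliver hydride to give the (6R) allylic alcohol, and catecholborane at −78 °C avoids hydroboration and 1,4-reduction.

Step 14
Reactants: 21 bis-silyl ether
Product: 22 (2Z,6R,9R)-eunicella-2,7(19)-diene-6,9,11-triol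
Conditions: TBAF, THF, 0 → 40 °C; aq. NH4Cl
Reagents that add atoms: none
Why: Fluoride-mediated desilylation removes both triethylsilyl ethers without affecting the allylic alcohol or the olefins.

Step 15
Reactants: 22 triol
Product: 23 (1S,2Z,6R,9R,10S,11R,14R)-6,9-diacetoxyeunicella-2,7(19)-dien-11-ol (CNP0303839.1)
Conditions: Ac2O, pyridine, DMAP (cat.), CH2Cl2, 0 °C → rt
Reagents that add atoms: acetic anhydride, CC(=O)OC(C)=O
Why: DMAP-catalysed acetylation of the two secondary alcohols; the hindered tertiary C11–OH should not acylate under these conditions.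

**Compound list**

1 | (R)-(−)-α-phellandrene, (5R)-2-methyl-5-(propan-2-yl)cyclohexa-1,3-diene | CC1=CC[C@H](C(C)C)C=C1 | starting material
2 | acetoxyacetyl chloride | CC(=O)OCC(=O)Cl | starting material
3 | acetoxyketene | CC(=O)OC=C=O | intermediate
4 | 2-methyl-7-oxo-5-(propan-2-yl)bicyclo[4.2.0]oct-2-en-8-yl acetate (cis-fused, anti to iPr, endo-OAc) | O=C1[C@@H](OC(C)=O)[C@@H]2[C@H]1[C@@H](C(C)C)CC=C2C | intermediate
5 | 2-hydroxy-2-methyl-7-oxo-5-(propan-2-yl)bicyclo[4.2.0]octan-8-yl acetate (OH anti to cyclobutane) | O=C1[C@@H](OC(C)=O)[C@@H]2[C@H]1[C@@H](C(C)C)CC[C@@]2(C)O | intermediate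
6 | 2-methyl-7-oxo-5-(propan-2-yl)-2-(triethylsilyloxy)bicyclo[4.2.0]octan-8-yl acetate | O=C1[C@@H](OC(C)=O)[C@@H]2[C@H]1[C@@H](C(C)C)CC[C@@]2(C)O[Si](CC)(CC)CC | intermediate
7 | isopropenylmagnesium bromide | C=C(C)[Mg]Br | starting material
8 | bromomagnesium alkoxide of 8-acetoxy-7-isopropenyl-2-methyl-5-(propan-2-yl)-2-(triethylsilyloxy)bicyclo[4.2.0]octan-7-ol | C=C(C)[C@]1(O[Mg]Br)[C@@H](OC(C)=O)[C@@H]2[C@H]1[C@@H](C(C)C)CC[C@@]2(C)O[Si](CC)(CC)CC | intermediate
9 | 2-methyl-5-(propan-2-yl)-7-(prop-1-en-2-yl)-2-(triethylsilyloxy)bicyclo[4.2.0]octane-7,8-diol (cis-diol) | C=C(C)[C@]1(O)[C@@H](O)[C@@H]2[C@H]1[C@@H](C(C)C)CC[C@@]2(C)O[Si](CC)(CC)CC | intermediate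
10 | 2-methyl-6-(2-methylprop-2-enoyl)-5-(propan-2-yl)-2-(triethylsilyloxy)cyclohexane-1-carbaldehyde (CHO/acyl cis) | O=C[C@@H]1[C@H](C(=O)C(C)=C)[C@@H](C(C)C)CC[C@@]1(C)O[Si](CC)(CC)CC | intermediate
11 | methyl 2-(bromomethyl)acrylate | C=C(CBr)C(=O)OC | starting material
12 | [2-(methoxycarbonyl)prop-2-enyl]indium | C=C(C[In])C(=O)OC | intermediate
13 | methyl (4R)-4-hydroxy-2-methylidene-4-[2-methyl-6-(2-methylprop-2-enoyl)-5-(propan-2-yl)-2-(triethylsilyloxy)cyclohexyl]butanoate | C=C(C[C@@H](O)[C@@H]1[C@H](C(=O)C(C)=C)[C@@H](C(C)C)CC[C@@]1(C)O[Si](CC)(CC)CC)C(=O)OC | intermediate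
14 | 4-O-triethylsilyl ether of 13 | C=C(C[C@@H](O[Si](CC)(CC)CC)[C@@H]1[C@H](C(=O)C(C)=C)[C@@H](C(C)C)CC[C@@]1(C)O[Si](CC)(CC)CC)C(=O)OC | intermediate
15 | methyl (4R)-4-{6-[(1R)-1-hydroxy-2-methylprop-2-enyl]-2-methyl-5-(propan-2-yl)-2-(triethylsilyloxy)cyclohexyl}-2-methylidene-4-(triethylsilyloxy)butanoate | C=C(C[C@@H](O[Si](CC)(CC)CC)[C@@H]1[C@H]([C@@H](O)C(C)=C)[C@@H](C(C)C)CC[C@@]1(C)O[Si](CC)(CC)CC)C(=O)OC | intermediate
16 | seco acid, the carboxylic acid of 15 | C=C(C[C@@H](O[Si](CC)(CC)CC)[C@@H]1[C@H]([C@@H](O)C(C)=C)[C@@H](C(C)C)CC[C@@]1(C)O[Si](CC)(CC)CC)C(=O)O | intermediate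
17 | mixed anhydride of 16 with 2-methyl-6-nitrobenzoic acid | C=C(C[C@@H](O[Si](CC)(CC)CC)[C@@H]1[C@H]([C@@H](O)C(C)=C)[C@@H](C(C)C)CC[C@@]1(C)O[Si](CC)(CC)CC)C(=O)OC(=O)c1c(C)cccc1[N+](=O)[O-] | intermediate
18 | eight-membered α-methylene lactone (O–C2 ester of the C6 acid; (2R)-isopropenyl, (9R)-OTES, 11-OTES) | C=C1C[C@@H](O[Si](CC)(CC)CC)[C@@H]2[C@H]([C@@H](OC1=O)C(C)=C)[C@@H](C(C)C)CC[C@@]2(C)O[Si](CC)(CC)CC | intermediate
19 | 2,3-dimethylene-oxocane (enol ether of 18) | C=C1C[C@@H](O[Si](CC)(CC)CC)[C@@H]2[C@H]([C@@H](OC1=C)C(C)=C)[C@@H](C(C)C)CC[C@@]2(C)O[Si](CC)(CC)CC | intermediate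
20 | (2Z,9R)-9,11-bis(triethylsilyloxy)eunicella-2,7(19)-dien-6-one | C=C1C[C@@H](O[Si](CC)(CC)CC)[C@@H]2[C@H](/C=C(/C)CCC1=O)[C@@H](C(C)C)CC[C@@]2(C)O[Si](CC)(CC)CC | intermediate
21 | (2Z,6R,9R)-9,11-bis(triethylsilyloxy)eunicella-2,7(19)-dien-6-ol | C=C1C[C@@H](O[Si](CC)(CC)CC)[C@@H]2[C@H](/C=C(/C)CC[C@H]1O)[C@@H](C(C)C)CC[C@@]2(C)O[Si](CC)(CC)CC | intermediate
22 | (2Z,6R,9R)-eunicella-2,7(19)-diene-6,9,11-triol | C=C1C[C@@H](O)[C@@H]2[C@H](/C=C(/C)CC[C@H]1O)[C@@H](C(C)C)CC[C@@]2(C)O | intermediate
23 | (1S,2Z,6R,9R,10S,11R,14R)-6,9-diacetoxyeunicella-2,7(19)-dien-11-ol, CNP0303839.1 | C=C1C[C@@H](OC(C)=O)[C@@H]2[C@H](/C=C(/C)CC[C@H]1OC(C)=O)[C@@H](C(C)C)CC[C@@]2(C)O | target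

**Step count and risks**

Total step count: 15. Longest linear sequence: 15 steps from 1 (fully linear).

Steps most likely to fail:

1. Step 12 (Claisen ring expansion). What may go wrong: oligomerisation or hydrolysis of the cross-conjugated alkoxydiene, or hetero-Diels–Alder dimerisation of the α-methylene ketone at the temperature the shift needs, outrunning the rearrangement. Fallback, setting out from 18 and returning at 20: the exocyclic methylene is masked before the ring expansion. Conjugate addition of benzeneselenolate (PhSeSePh, NaBH4, EtOH, 0 °C) to 18 should give the α-(phenylselanylmethyl) lactone F1 as C7 epimers. Petasis methylenation gives the simple 2-methylene-oxocane F2. Thermal Claisen ring expansion, now without a diene or enone in play, gives the saturated ten-membered ketone F3. Oxidation (H2O2, pyridine, CH2Cl2, 0 °C → rt) and selenoxide syn-elimination, for which only the C7–H is available, regenerates the exocyclic methylene and gives 20.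

2. Step 10 (eight-membered lactonisation). What may go wrong: intermolecular acylation (diolide and oligomers) outrunning closure of the medium ring at the hindered allylic carbinol. Fallback, setting out from 10 and returning at 18: the ring is closed by C8–C9 bond formation with the ester already in place. Chemoselective acetalisation of the aldehyde (HC(OMe)3, PPTS cat., MeOH, 0 °C) gives the dimethyl acetal F4. Luche reduction gives the allylic alcohol F5. Esterification with 2-(bromomethyl)acrylic acid (DCC, DMAP cat., CH2Cl2, 0 °C) gives the bromomethyl acrylate F6. Mild acetal hydrolysis (PPTS, wet acetone) gives the aldehyde F7. Intramolecular indium-mediated Barbier allylation at high dilution (In, THF/H2O) closes the lactone to the hydroxy lactone F8, which is silylated at once (TESOTf, 2,6-lutidine, −78 °C) to give 18. In this sequence C9 is set in the cyclisation and the (9R) isomer has to be selected.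

3. Step 6 (allylation of the C9 aldehyde). What may go wrong: insufficient facial selectivity (Felkin versus anti-Felkin addition) at the α-branched aldehyde. Fallback, setting out from 10 and returning at 13: substrate control is replaced by catalyst control. A chromium-catalysed asymmetric Nozaki–Hiyama–Kishi allylation with 11 (CrCl2 cat., chiral bis(oxazolinyl)carbazole ligand chosen for the (9R) sense, Mn, TMSCl, THF, rt) should give the (9R) trimethylsilyl ether F9. Mild acid methanolysis (citric acid, MeOH, 0 °C) then gives 13.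

**Further compounds**

F1 | step 12 | α-(phenylselanylmethyl) eight-membered lactone (C7 epimers; otherwise as 18) | c1ccccc1[Se]CC1C[C@@H](O[Si](CC)(CC)CC)[C@@H]2[C@H]([C@@H](OC1=O)C(C)=C)[C@@H](C(C)C)CC[C@@]2(C)O[Si](CC)(CC)CC
F2 | step 12 | 2-methylene-3-(phenylselanylmethyl)oxocane (enol ether of F1) | c1ccccc1[Se]CC1C[C@@H](O[Si](CC)(CC)CC)[C@@H]2[C@H]([C@@H](OC1=C)C(C)=C)[C@@H](C(C)C)CC[C@@]2(C)O[Si](CC)(CC)CC
F3 | step 12 | (2Z)-7-(phenylselanylmethyl)-9,11-bis(triethylsilyloxy)eunicell-2-en-6-one (C7 epimers) | c1ccccc1[Se]CC1C[C@@H](O[Si](CC)(CC)CC)[C@@H]2[C@H](/C=C(/C)CCC1=O)[C@@H](C(C)C)CC[C@@]2(C)O[Si](CC)(CC)CC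
F4 | step 10 | dimethyl acetal of 10 | COC(OC)[C@@H]1[C@H](C(=O)C(C)=C)[C@@H](C(C)C)CC[C@@]1(C)O[Si](CC)(CC)CC
F5 | step 10 | (1R)-allylic alcohol from F4 | COC(OC)[C@@H]1[C@H]([C@@H](O)C(C)=C)[C@@H](C(C)C)CC[C@@]1(C)O[Si](CC)(CC)CC
F6 | step 10 | 2-(bromomethyl)acrylate ester of F5 | COC(OC)[C@@H]1[C@H]([C@@H](OC(=O)C(=C)CBr)C(C)=C)[C@@H](C(C)C)CC[C@@]1(C)O[Si](CC)(CC)CC
F7 | step 10 | aldehyde from F6 | O=C[C@@H]1[C@H]([C@@H](OC(=O)C(=C)CBr)C(C)=C)[C@@H](C(C)C)CC[C@@]1(C)O[Si](CC)(CC)CC
F8 | step 10 | eight-membered α-methylene lactone with free (9R)-OH | C=C1C[C@@H](O)[C@@H]2[C@H]([C@@H](OC1=O)C(C)=C)[C@@H](C(C)C)CC[C@@]2(C)O[Si](CC)(CC)CC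
F9 | step 6 | 4-O-trimethylsilyl ether of 13 | C=C(C[C@@H](O[Si](C)(C)C)[C@@H]1[C@H](C(=O)C(C)=C)[C@@H](C(C)C)CC[C@@]1(C)O[Si](CC)(CC)CC)C(=O)OC
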